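**Plan**

1. Numbering used: spiro[4.5]decene C1 (side chain), C4 (Me), C5 (spiro), C7 (O), C8=C9; furanone O1, C2(=O), C3(Me), C4, C5(=CH). Retrosynthesis: cut the ester C–O, then the furanone at O1–C5 and C2–C3, which removes one CO2 and leaves a (Z)-2-iodo-1,3-enyne; cut this at its C=C (iodo-olefination of an ynal) and at the alkyne (from an aldehyde).
2. Feature that allows the key event: O1–C2(=O) of the 5-ylidene-3-methylfuran-2(5H)-one is an intact CO2 unit between C3 and C5. An alkenyl metal at C3, whose C4 carries cis to the metal the alkyne that becomes C5 and the exocyclic carbon, takes up CO2 at C3 and then closes O1–C5 by 5-exo-dig attack.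
3. The cyclohexene ring is cut at C8=C9 (aldol condensation), C9–C10 (one-carbon Wittig homologation) and C5–C6 (enolate alkylation), which leads back to dihydronepetalactone and nepetalactone.
4. Forward: iridoid cyclopentane → quaternary C5 → cyclohexenone → C7 carbinol → dibromoalkene, ynal, (Z)-iodoenyne → CO2 annulation to the butenolide → desilylation and esterification.
5. Stereochemistry: C1 and C4 from nepetalactone; side-chain methyl centre from convex-face hydrogenation; C5 from cis-fused enolate alkylation; C7 from CBS reduction; iodoalkene geometry from the Stork–Zhao olefination; ylidene Z geometry from anti oxyargentation.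

Key step: step 13

Remark: cis,trans-nepetalactone 1, the main lactone of commercial catnip oil, is taken as the purchasable chiral-pool starting material, and the alkenyllithium of step 13 is taken to hold its double-bond geometry at −78 °C.

**Step 1**
Reactants: 1 (4aS,7S,7aR)-nepetalactone
Product: 2 (4S,4aR,7S,7aR)-4,7-dimethylhexahydrocyclopenta[c]pyran-1(3H)-one (dihydronepetalactone)
Conditions: H2 (1 atm), Pd/C, EtOAc, rt
Reagents that add atoms: none
Why: Heterogeneous hydrogenation of the enol-ether C3=C4 bond should occur on the convex face of the cis-fused bicycle (the face of H-4a and H-7a), which sets C4 as S, the later side-chain methyl centre.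

**Step 2**
Reactants: 2 dihydronepetalactone
Product: 4 (4S,4aR,7S,7aR)-7a-(but-2-yn-1-yl)-4,7-dimethylhexahydrocyclopenta[c]pyran-1(3H)-one, via lithium enolate 3 (not isolated)
Conditions: LiN(i-Pr)2 (1.15 equiv), THF, −78 °C; then 1-bromobut-2-yne (1.5 equiv), DMPU, −78 → −20 °C
Reagents that add atoms: 1-bromobut-2-yne CC#CCBr
Why: Lactone enolate alkylation with a propargylic bromide; the electrophile should enter on the convex face (that of H-4a), the only mode that keeps the six–five ring fusion cis, so the butynyl arm ends trans to the C4a–C4 bond and the quaternary (future spiro) centre is fixed.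

**Step 3**
Reactants: 4 butynyl lactone
Product: 5 (4S,4aR,7S,7aR)-4,7-dimethyl-7a-(2-oxobutyl)hexahydrocyclopenta[c]pyran-1(3H)-one
Conditions: Ph3PAuNTf2 (3 mol %), H2O (5 equiv), 1,4-dioxane, 60 °C
Reagents that add atoms: water O
Why: Gold-catalysed alkyne hydration with anchimeric help of the lactone carbonyl (5-exo-dig attack of the carbonyl oxygen on the nearer alkyne carbon) should place the ketone on the carbon γ to the lactone carbonyl, giving the ethyl ketone and not the methyl ketone.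

**Step 4**
Reactants: 5 keto lactone
Product: 6 (4S,4aR,7S,7aR)-7a-(2-hydroxybutyl)-4,7-dimethyloctahydrocyclopenta[c]pyran-1-ol (epimers at C1 and at the carbinol carbon)
Conditions: i-Bu2AlH (3.3 equiv), CH2Cl2, −78 °C; aq. potassium sodium tartrate
Reagents that add atoms: none
Why: Partial reduction of the lactone stops at the lactol at −78 °C (stable tetrahedral aluminate) while the ketone is reduced to the carbinol, which step 6 re-oxidises, so the epimer mixture is of no consequence.

**Step 5**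
Reactants: 6 hydroxy lactol
Product: 7 (2S)-2-[(1R,2R,3S)-2-(2-hydroxybutyl)-2-(2-methoxyethenyl)-3-methylcyclopentyl]propan-1-ol (E/Z and carbinol epimers)
Conditions: Ph3P(CH2OMe)Cl (5 equiv), KN(SiMe3)2 (4.8 equiv), THF, 0 °C → rt
Reagents that add atoms: (methoxymethyl)triphenylphosphonium chloride COC[P+](c1ccccc1)(c1ccccc1)c1ccccc1.[Cl-]
Why: Wittig methoxymethylenation of the open hydroxy-aldehyde form of the lactol adds the one carbon (C9) that the former lactone carbonyl carbon (C10) needs and frees the primary alcohol of the side chain.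

**Step 6**
Reactants: 7 enol ether diol
Product: 8 (2S)-2-[(1R,2R,3S)-2-(2-methoxyethenyl)-3-methyl-2-(2-oxobutyl)cyclopentyl]propanal
Conditions: (n-Pr4N)RuO4 (5 mol %), N-methylmorpholine N-oxide (3 equiv), 4 Å MS, CH2Cl2, rt
Reagents that add atoms: none
Why: Ley–Griffith oxidation takes the primary alcohol to the aldehyde and the secondary one to the ketone under neutral conditions that should spare the enol ether and the α-stereocentre.

**Step 7**
Reactants: 8 keto aldehyde enol ether
Product: 9 1-[(1R,2R,5S)-2-[(2S)-4,4-dibromobut-3-en-2-yl]-1-(2-methoxyethenyl)-5-methylcyclopentyl]butan-2-one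
Conditions: CBr4 (2 equiv), PPh3 (4 equiv), Et3N (2 equiv), CH2Cl2, 0 °C
Reagents that add atoms: carbon tetrabromide BrC(Br)(Br)Br
Why: Ramirez dibromo-olefination (first stage of the Corey–Fuchs sequence) is aldehyde-selective over the ethyl ketone, and the amine buffer should protect the enol ether and the α-centre.

**Step 8**
Reactants: 9 dibromoalkene ketone
Product: 11 (1R,4S,5S)-1-[(2S)-4,4-dibromobut-3-en-2-yl]-4,8-dimethylspiro[4.5]dec-8-en-7-one, via keto aldehyde 10 (not isolated)
Conditions: 1 M HCl, THF, rt; then pyrrolidine (0.3 equiv), AcOH (0.3 equiv), PhMe, 70 °C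
Reagents that add atoms: none
Why: Acid hydrolysis of the enol ether unmasks the C9 aldehyde and amine/acid-mediated intramolecular aldol condensation of the 1,5-keto aldehyde (the ethyl ketone α-carbon C8 onto C9) can only close the six-membered ring, giving the 2-methylcyclohex-2-enone without creating a stereocentre.

**Step 9**
Reactants: 11 spiro enone
Product: 12 (1R,4S,5S,7S)-1-[(2S)-4,4-dibromobut-3-en-2-yl]-4,8-dimethylspiro[4.5]dec-8-en-7-ol
Conditions: (R)-2-methyl-CBS-oxazaborolidine (0.3 equiv), BH3·SMe2 (0.7 equiv), THF, −30 °C; MeOH, then aqueous work-up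
Reagents that add atoms: none
Why: Corey–Bakshi–Shibata 1,2-reduction under reagent control, with the α-methyl alkenyl carbon C8 acting as the large group and C6H2 as the small one, should deliver hydride to the face that gives the 7S carbinol.

**Step 10**
Reactants: 12 allylic alcohol
Product: 13 tert-butyl{[(1R,4S,5S,7S)-1-[(2S)-4,4-dibromobut-3-en-2-yl]-4,8-dimethylspiro[4.5]dec-8-en-7-yl]oxy}dimethylsilane
Conditions: t-BuMe2SiCl (1.5 equiv), imidazole (3 equiv), DMF, rt
Reagents that add atoms: tert-butyl(chloro)dimethylsilane CC(C)(C)[Si](C)(C)Cl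
Why: Standard silylation masks the carbinol against the organolithium steps that follow and leaves C7 untouched.

**Step 11**
Reactants: 13 silyl ether
Product: 15 (4S)-4-[(1R,4S,5S,7S)-7-{[tert-butyl(dimethyl)silyl]oxy}-4,8-dimethylspiro[4.5]dec-8-en-1-yl]pent-2-ynal, via lithium acetylide 14 (not isolated)
Conditions: n-BuLi (2.2 equiv), THF, −78 °C; then DMF (5 equiv), −78 → 0 °C; aq. KH2PO4
Reagents that add atoms: N,N-dimethylformamide CN(C)C=O
Why: Second stage of the Corey–Fuchs sequence (bromine–lithium exchange, α-elimination with 1,2-shift, deprotonation) gives the lithium acetylide, which is formylated by DMF; the propargylic methyl centre is not acidic enough to be touched.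

**Step 12**
Reactants: 15 ynal
Product: 16 tert-butyl{[(1R,4S,5S,7S)-1-[(2S,5Z)-6-iodohept-5-en-3-yn-2-yl]-4,8-dimethylspiro[4.5]dec-8-en-7-yl]oxy}dimethylsilane
Conditions: Ph3P(Et)I (1.6 equiv), n-BuLi (1.6 equiv), THF, rt; I2 (1.55 equiv), −78 °C; NaN(SiMe3)2 (1.5 equiv), −78 → −20 °C; then 15, −78 °C
Reagents that add atoms: ethyltriphenylphosphonium iodide CC[P+](c1ccccc1)(c1ccccc1)c1ccccc1.[I-]; iodine II
Why: Stork–Zhao-type Wittig olefination with (1-iodoethylidene)triphenylphosphorane is kinetically Z-selective, which places iodine cis to the alkynyl group, the geometry the ring closure needs.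

**Step 13**
Reactants: 16 (Z)-iodoenyne
Product: 20 (5Z)-5-{(2S)-2-[(1R,4S,5S,7S)-7-{[tert-butyl(dimethyl)silyl]oxy}-4,8-dimethylspiro[4.5]dec-8-en-1-yl]propylidene}-3-methylfuran-2(5H)-one, via alkenyllithium 17 (not isolated), via lithium enynoate 18 (not isolated), via enynoic acid 19 (not isolated)
Conditions: t-BuLi (2.1 equiv), Et2O, −78 °C; CO2 (1 atm, dried), −78 → 0 °C; then AcOH (1.05 equiv), AgNO3 (1.2 equiv), MeOH, rt, dark
Reagents that add atoms: carbon dioxide O=C=O
Why: Iodine–lithium exchange gives alkenyllithium 17 with retention of geometry, and its attack on CO2 forms the C2–C3 bond (carboxylate 18, then acid 19 on buffering with AcOH). Monovalent silver then binds the alkyne and the cis carboxyl oxygen adds anti to it at the nearer alkyne carbon, forming the O1–C5 bond, and protonolysis of the alkenylsilver releases the butenolide. The closest known reaction types are the carboxylation of alkenyllithiums and the silver-catalysed lactonisation of (Z)-2-en-4-ynoic acids, run here in one flask so that CO2 is stitched in as the O1–C2(=O) unit in a formal (3+2) annulation. The furanone ring closes in the 5-exo-dig mode. No new stereocentre arises; the Z geometry of the exocyclic C5=C bond follows from anti oxyargentation and retentive protonolysis, and the propargylic methyl centre is not touched. The step needs 5-exo over 6-endo closure (2-pyranone), which silver and the branched carbon at the far alkyne terminus should secure, and it needs the alkene geometry to survive, which the low-temperature exchange should secure; AgNO3 is in slight excess because one equivalent is lost as AgI.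

**Step 14**
Reactants: 20 silyl butenolide
Product: 21 (5Z)-5-{(2S)-2-[(1R,4S,5S,7S)-7-hydroxy-4,8-dimethylspiro[4.5]dec-8-en-1-yl]propylidene}-3-methylfuran-2(5H)-one
Conditions: HF·pyridine, pyridine/THF, 0 °C → rt
Reagents that add atoms: none
Why: Buffered acidic fluoride desilylation should free the allylic alcohol without opening the base-sensitive ylidene butenolide.

**Step 15**
Reactants: 21 hydroxy butenolide
Product: 22 (1R,4S,5S,7S)-4,8-dimethyl-1-{(2S)-1-[(2Z)-4-methyl-5-oxofuran-2(5H)-ylidene]propan-2-yl}spiro[4.5]dec-8-en-7-yl 3-phenylpropanoate (CNP0260277.1)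
Conditions: 3-phenylpropanoyl chloride (1.5 equiv), pyridine, DMAP (0.1 equiv), CH2Cl2, 0 °C → rt
Reagents that add atoms: 3-phenylpropanoyl chloride O=C(Cl)CCc1ccccc1
Why: DMAP-catalysed acylation of the secondary allylic alcohol by the acid chloride proceeds at oxygen with retention at C7 and gives the target.

**Compound list**

1 | (4aS,7S,7aR)-4,7-dimethyl-5,6,7,7a-tetrahydrocyclopenta[c]pyran-1(4aH)-one (cis,trans-nepetalactone) | O1C=C(C)[C@H]2CC[C@H](C)[C@H]2C1=O | starting material
2 | (4S,4aR,7S,7aR)-4,7-dimethylhexahydrocyclopenta[c]pyran-1(3H)-one | O1C[C@@H](C)[C@H]2CC[C@H](C)[C@H]2C1=O | intermediate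
3 | lithium enolate of 2 (lithium (4S,4aR,7S)-4,7-dimethyl-3,4,4a,5,6,7-hexahydrocyclopenta[c]pyran-1-olate) | O1C[C@@H](C)[C@H]2CC[C@H](C)C2=C1O[Li] | intermediate (not isolated)
4 | (4S,4aR,7S,7aR)-7a-(but-2-yn-1-yl)-4,7-dimethylhexahydrocyclopenta[c]pyran-1(3H)-one | O1C[C@@H](C)[C@H]2CC[C@H](C)[C@@]2(CC#CC)C1=O | intermediate
5 | (4S,4aR,7S,7aR)-4,7-dimethyl-7a-(2-oxobutyl)hexahydrocyclopenta[c]pyran-1(3H)-one | O1C[C@@H](C)[C@H]2CC[C@H](C)[C@@]2(CC(=O)CC)C1=O | intermediate
6 | (4S,4aR,7S,7aR)-7a-(2-hydroxybutyl)-4,7-dimethyloctahydrocyclopenta[c]pyran-1-ol (epimers at C1 and the carbinol carbon) | O1C[C@@H](C)[C@H]2CC[C@H](C)[C@@]2(CC(O)CC)C1O | intermediate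
7 | (2S)-2-[(1R,2R,3S)-2-(2-hydroxybutyl)-2-(2-methoxyethenyl)-3-methylcyclopentyl]propan-1-ol (E/Z and carbinol epimers) | OC[C@@H](C)[C@H]2CC[C@H](C)[C@@]2(CC(O)CC)C=COC | intermediate
8 | (2S)-2-[(1R,2R,3S)-2-(2-methoxyethenyl)-3-methyl-2-(2-oxobutyl)cyclopentyl]propanal (E/Z) | O=C[C@@H](C)[C@H]2CC[C@H](C)[C@@]2(CC(=O)CC)C=COC | intermediate
9 | 1-[(1R,2R,5S)-2-[(2S)-4,4-dibromobut-3-en-2-yl]-1-(2-methoxyethenyl)-5-methylcyclopentyl]butan-2-one (E/Z) | BrC(Br)=C[C@@H](C)[C@H]2CC[C@H](C)[C@@]2(CC(=O)CC)C=COC | intermediate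
10 | 2-[(1S,2R,5S)-2-[(2S)-4,4-dibromobut-3-en-2-yl]-5-methyl-1-(2-oxobutyl)cyclopentyl]acetaldehyde | BrC(Br)=C[C@@H](C)[C@H]2CC[C@H](C)[C@@]2(CC(=O)CC)CC=O | intermediate (not isolated)
11 | (1R,4S,5S)-1-[(2S)-4,4-dibromobut-3-en-2-yl]-4,8-dimethylspiro[4.5]dec-8-en-7-one | BrC(Br)=C[C@@H](C)[C@H]2CC[C@H](C)[C@@]23CC=C(C)C(=O)C3 | intermediate
12 | (1R,4S,5S,7S)-1-[(2S)-4,4-dibromobut-3-en-2-yl]-4,8-dimethylspiro[4.5]dec-8-en-7-ol | BrC(Br)=C[C@@H](C)[C@H]2CC[C@H](C)[C@@]23CC=C(C)[C@@H](O)C3 | intermediate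
13 | tert-butyl{[(1R,4S,5S,7S)-1-[(2S)-4,4-dibromobut-3-en-2-yl]-4,8-dimethylspiro[4.5]dec-8-en-7-yl]oxy}dimethylsilane | BrC(Br)=C[C@@H](C)[C@H]2CC[C@H](C)[C@@]23CC=C(C)[C@@H](O[Si](C)(C)C(C)(C)C)C3 | intermediate
14 | lithium (3S)-3-[(1R,4S,5S,7S)-7-{[tert-butyl(dimethyl)silyl]oxy}-4,8-dimethylspiro[4.5]dec-8-en-1-yl]but-1-yn-1-ide | [Li]C#C[C@@H](C)[C@H]2CC[C@H](C)[C@@]23CC=C(C)[C@@H](O[Si](C)(C)C(C)(C)C)C3 | intermediate (not isolated)
15 | (4S)-4-[(1R,4S,5S,7S)-7-{[tert-butyl(dimethyl)silyl]oxy}-4,8-dimethylspiro[4.5]dec-8-en-1-yl]pent-2-ynal | O=CC#C[C@@H](C)[C@H]2CC[C@H](C)[C@@]23CC=C(C)[C@@H](O[Si](C)(C)C(C)(C)C)C3 | intermediate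
16 | tert-butyl{[(1R,4S,5S,7S)-1-[(2S,5Z)-6-iodohept-5-en-3-yn-2-yl]-4,8-dimethylspiro[4.5]dec-8-en-7-yl]oxy}dimethylsilane | C/C(I)=C/C#C[C@@H](C)[C@H]2CC[C@H](C)[C@@]23CC=C(C)[C@@H](O[Si](C)(C)C(C)(C)C)C3 | intermediate
17 | (2E,6S)-6-[(1R,4S,5S,7S)-7-{[tert-butyl(dimethyl)silyl]oxy}-4,8-dimethylspiro[4.5]dec-8-en-1-yl]-2-lithiohept-2-en-4-yne (lithium cis to the alkyne) | C/C([Li])=C/C#C[C@@H](C)[C@H]2CC[C@H](C)[C@@]23CC=C(C)[C@@H](O[Si](C)(C)C(C)(C)C)C3 | intermediate (not isolated)
18 | lithium (2Z,6S)-6-[(1R,4S,5S,7S)-7-{[tert-butyl(dimethyl)silyl]oxy}-4,8-dimethylspiro[4.5]dec-8-en-1-yl]-2-methylhept-2-en-4-ynoate | C/C(C(=O)O[Li])=C/C#C[C@@H](C)[C@H]2CC[C@H](C)[C@@]23CC=C(C)[C@@H](O[Si](C)(C)C(C)(C)C)C3 | intermediate (not isolated)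
19 | (2Z,6S)-6-[(1R,4S,5S,7S)-7-{[tert-butyl(dimethyl)silyl]oxy}-4,8-dimethylspiro[4.5]dec-8-en-1-yl]-2-methylhept-2-en-4-ynoic acid | C/C(C(=O)O)=C/C#C[C@@H](C)[C@H]2CC[C@H](C)[C@@]23CC=C(C)[C@@H](O[Si](C)(C)C(C)(C)C)C3 | intermediate (not isolated)
20 | (5Z)-5-{(2S)-2-[(1R,4S,5S,7S)-7-{[tert-butyl(dimethyl)silyl]oxy}-4,8-dimethylspiro[4.5]dec-8-en-1-yl]propylidene}-3-methylfuran-2(5H)-one | CC1=C/C(=C/[C@@H](C)[C@H]2CC[C@H](C)[C@@]23CC=C(C)[C@@H](O[Si](C)(C)C(C)(C)C)C3)OC1=O | intermediate
21 | (5Z)-5-{(2S)-2-[(1R,4S,5S,7S)-7-hydroxy-4,8-dimethylspiro[4.5]dec-8-en-1-yl]propylidene}-3-methylfuran-2(5H)-one | CC1=C/C(=C/[C@@H](C)[C@H]2CC[C@H](C)[C@@]23CC=C(C)[C@@H](O)C3)OC1=O | intermediate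
22 | (1R,4S,5S,7S)-4,8-dimethyl-1-{(2S)-1-[(2Z)-4-methyl-5-oxofuran-2(5H)-ylidene]propan-2-yl}spiro[4.5]dec-8-en-7-yl 3-phenylpropanoate | CC1=C/C(=C/[C@@H](C)[C@H]2CC[C@H](C)[C@@]23CC=C(C)[C@@H](OC(=O)CCc2ccccc2)C3)OC1=O | target

**Totals**

Total step count: 15. Longest linear sequence: 15 steps (the route is linear from 1).

**Steps most likely to fail**

Step 2. The ring-fusion enolate is hindered and the required convex face carries the neighbouring C7 methyl, so alkylation may be slow, may be overtaken by proton transfer, or may occur partly on the other face. The fallback sets out from 2 and comes back at 4, and makes the enolate from an open-chain ester where only the bulk of the neighbouring side chain decides the face. Compound 2 is saponified (KOH, aq. MeOH) and the hydroxy carboxylate is silylated (t-BuPh2SiCl, imidazole, DMF; then K2CO3, aq. MeOH to cleave the silyl ester) to (1R,2R,5S)-2-[(2S)-1-{[tert-butyl(diphenyl)silyl]oxy}propan-2-yl]-5-methylcyclopentane-1-carboxylic acid F1. MeI and K2CO3 in DMF give its methyl ester F2. LiN(i-Pr)2 and then 1-bromobut-2-yne should alkylate the ester enolate anti to the silyloxypropyl group to give methyl (1R,2R,5S)-1-(but-2-yn-1-yl)-2-[(2S)-1-{[tert-butyl(diphenyl)silyl]oxy}propan-2-yl]-5-methylcyclopentane-1-carboxylate F3. n-Bu4NF in THF removes the silyl group and the freed alkoxide closes the lactone to 4.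

Step 13. The alkenyllithium may be protonated or lose its geometry before it meets CO2, and the carboxyl group may close in the 6-endo sense to a 2-pyranone. The fallback sets out from 13 and comes back at 20, and takes the ring oxygen and carbonyl from an iodo acid in place of CO2. n-BuLi (2.1 equiv, THF, −78 °C) followed by aq. NH4Cl converts 13 into tert-butyl{[(1R,4S,5S,7S)-1-[(2S)-but-3-yn-2-yl]-4,8-dimethylspiro[4.5]dec-8-en-7-yl]oxy}dimethylsilane F4. Sonogashira coupling of this alkyne with (Z)-3-iodo-2-methylprop-2-enoic acid (Pd(PPh3)4, CuI, Et3N, MeCN) is followed in the same flask by 5-exo-dig lactonisation of the enynoic acid and should give 20.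

Step 9. Hydride delivery may show poor facial selectivity, because the two flanks of the ketone (the alkenyl carbon and the CH2 on the quaternary spiro carbon) are of similar size and the spiro environment may oppose the catalyst. The fallback sets out from 11 and comes back at 12, and uses substrate control followed by inversion. NaBH4 with CeCl3·7H2O in MeOH at −78 °C (Luche reduction) reduces 11; if the epimer (1R,4S,5S,7R)-1-[(2S)-4,4-dibromobut-3-en-2-yl]-4,8-dimethylspiro[4.5]dec-8-en-7-ol F5 predominates, or after separation of the epimers, it is inverted by Mitsunobu esterification (4-nitrobenzoic acid, PPh3, diisopropyl azodicarboxylate, THF) to (1R,4S,5S,7S)-1-[(2S)-4,4-dibromobut-3-en-2-yl]-4,8-dimethylspiro[4.5]dec-8-en-7-yl 4-nitrobenzoate F6. K2CO3 in MeOH then frees 12.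

**Further compounds**

F1 | step 2 | (1R,2R,5S)-2-[(2S)-1-{[tert-butyl(diphenyl)silyl]oxy}propan-2-yl]-5-methylcyclopentane-1-carboxylic acid | CC(C)(C)[Si](c1ccccc1)(c1ccccc1)OC[C@@H](C)[C@H]2CC[C@H](C)[C@H]2C(=O)O
F2 | step 2 | methyl (1R,2R,5S)-2-[(2S)-1-{[tert-butyl(diphenyl)silyl]oxy}propan-2-yl]-5-methylcyclopentane-1-carboxylate | CC(C)(C)[Si](c1ccccc1)(c1ccccc1)OC[C@@H](C)[C@H]2CC[C@H](C)[C@H]2C(=O)OC
F3 | step 2 | methyl (1R,2R,5S)-1-(but-2-yn-1-yl)-2-[(2S)-1-{[tert-butyl(diphenyl)silyl]oxy}propan-2-yl]-5-methylcyclopentane-1-carboxylate | CC(C)(C)[Si](c1ccccc1)(c1ccccc1)OC[C@@H](C)[C@H]2CC[C@H](C)[C@@]2(CC#CC)C(=O)OC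
F4 | step 13 | tert-butyl{[(1R,4S,5S,7S)-1-[(2S)-but-3-yn-2-yl]-4,8-dimethylspiro[4.5]dec-8-en-7-yl]oxy}dimethylsilane | C#C[C@@H](C)[C@H]2CC[C@H](C)[C@@]23CC=C(C)[C@@H](O[Si](C)(C)C(C)(C)C)C3
F5 | step 9 | (1R,4S,5S,7R)-1-[(2S)-4,4-dibromobut-3-en-2-yl]-4,8-dimethylspiro[4.5]dec-8-en-7-ol | BrC(Br)=C[C@@H](C)[C@H]2CC[C@H](C)[C@@]23CC=C(C)[C@H](O)C3
F6 | step 9 | (1R,4S,5S,7S)-1-[(2S)-4,4-dibromobut-3-en-2-yl]-4,8-dimethylspiro[4.5]dec-8-en-7-yl 4-nitrobenzoate | BrC(Br)=C[C@@H](C)[C@H]2CC[C@H](C)[C@@]23CC=C(C)[C@@H](OC(=O)c2ccc(cc2)[N+](=O)[O-])C3
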